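The pitfall in a clean second-order plot is to read a catalyst order from it: Saturday's and Sunday's runs both charged 1 mol% free catalyst, so their rates cannot separate catalyst from concentration.

| flask | starting material | coupling partner | capture agent | free catalyst | remark |
|---|---|---|---|---|---|
| Saturday's | 0.49 M | 0.90 equiv | 9.8 mM | 1 mol% | the very flask that is asked about, followed so far |
| Sunday's | 0.73 M | 0.90 equiv | 9.8 mM | 1 mol% | run made earlier |
| flask | 0.49 M | 0.900 equiv | 9.80 mM | 1 mol% |  |

- Saturday's (time / min: target / %, starting material / %): 3.00: 11.9, 87.7; 5.00: 18.3, 81.4; 8.00: 26.5, 73.3; 15.0: 40.5, 59.5; 25.0: 52.2, 47.0; 40.0: 62.0, 37.4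
- Sunday's (time / min: target / %, starting material / %): 12.0: 41.4, 57.8; 25.0: 59.4, 39.8; 40.0: 69.2, 29.5; 50.0: 73.0, 26.7; 60.0: 74.9, 24.1; 80.0: 77.5, 22.0

(each reading ± 0.3 percentage points)

- factor on the rate of making target when 30% of the starting material are converted if coupling partner is charged twice over
- factor on the rate when 30% of the starting material are converted if free catalyst is charged at 5 mol% instead

I followed one catalyst molecule and gave it a fixed chance of leaving its round at each turnover. The reciprocal of that chance is the turnover capacity, the turnover number the charge reaches before it stops: target made, as a fraction of starting material charged, per fraction of catalyst charged. Sunday's run gained 2.6 percentage points over its last interval and stood at its last reading at target 77.5% with starting material 22.0% unused. I read that slowing as lost catalyst and took the last reading as an estimate of the capacity, 77.5.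

The working fraction of the catalyst at target fraction y is then one minus y over loading times capacity. Taking target equal to conversion and the rate proportional to working catalyst, at 30% conversion this is 61.3% at 1 mol% and 92.3% at 5 mol%, so I expected a factor of 7.53 on the rate. The capacity gave me no number for the coupling partner.

The forecast gave 2.5 for the doubled coupling partner and 1.2 for the catalyst, on a comparison it said “suggests about zero order or saturation”; my catalyst factor was higher.

The flask gives 1.19 for the doubled coupling partner and 6.14 for the catalyst at 5 mol%.

    starting material + free catalyst ⇌ catalyst intermediate A (K = 3.40 M⁻¹, k = 0.383 M⁻¹ s⁻¹)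
    catalyst intermediate A → catalyst intermediate B (k = 0.436 s⁻¹)
    coupling partner + catalyst intermediate B → catalyst intermediate C (k = 1.21 M⁻¹ s⁻¹)
    catalyst intermediate C ⇌ free catalyst + target (K = 0.381 M, k = 0.396 s⁻¹)
    catalyst intermediate C + capture agent → trapped intermediate (k = 0.0648 M⁻¹ s⁻¹)
    catalyst intermediate B → spent catalyst (k = 0.00204 s⁻¹)

Saturday's flask at 8.00 min held trapped intermediate 6.47% and spent catalyst 12.1%, together 18.6% of the catalyst, which is below the 33.9% lost that the capacity gives for target 26.3%, and my 7.53 stands above 6.14. At 800 min the same flask held spent catalyst 59.4%, trapped intermediate 40.6%, free catalyst 0% and target 73.6%, against 77.5% from the capacity.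

The numbers in the tables stem from a simulated flask for an exercise, noise included.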